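The earlier runs and the new flask come from a simulation for substances that don't exist, and the scatter is random.

The left-handed product was what grew in the oak run, to 19% of both substrates charged by 4.00 h, while the right-handed product read 2% or 0% against a scatter of 1.5 percentage points. I therefore took the left-handed product as the measure of conversion in that run.

| flask | left-handed substrate | right-handed substrate | coupling partner | precatalyst | added ligand | remark | time |
|---|---|---|---|---|---|---|---|
| oak | 0.040 M | 0.040 M | 0.050 M | 1 mM | 5.9 mM | run made earlier |  |
| flask | 0.020 M | 0.020 M | 0.0500 M | 1.0 mM | 5.9 mM |  | 20 h |

oak run (percent of the left-handed substrate and right-handed substrate together charged)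

| time / h | left-handed product / % | right-handed product / % |
|---|---|---|
| 0.200 | 2 | 2 |
| 0.667 | 7 | 0 |
| 1.00 | 5 | 2 |
| 1.50 | 9 | 0 |
| 2.50 | 10 | 0 |
| 3.00 | 18 | 0 |
| 4.00 | 19 | 0 |

(standard deviation of a reading: 1.5 percentage points)

- coupling partner is single-handed; left-handed substrate and right-handed substrate are mirror images of each other, charged as a racemate, each of them at the stated concentration
- the numbers in the tables scatter by 1.5 percentage points (one standard deviation)
- steps under discussion: coupling partner + left-handed substrate -> left-handed product; coupling partner + right-handed substrate -> right-handed product; left-handed substrate + racemization catalyst <-> right-handed substrate + racemization catalyst; coupling partner + precatalyst -> racemization catalyst + spent reagent; racemization catalyst + added ligand <-> idle complex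
- an excess is the difference of the two amounts in percent of their sum
- an excess is below zero if the other one leads
- the handed part of coupling partner does not stay in what it makes, so the products of the two hands are mirror images too

* left-handed product and right-handed product together, in percent of the left-handed substrate and right-handed substrate charged together, at 20 h
* excess of left-handed product over right-handed product in the product at 20 h
* whether the exchange between left-handed substrate and right-handed substrate keeps pace with the reaction: how far the product's excess at 20 h gets from its value without exchange to its value with instant exchange (above 80% keeps pace, below 20% hardly takes part, else lags behind)

The new flask looked odd to me: it held half the substrates of the oak run, yet I expected it to start by losing the same share of them per hour. The rate is proportional to substrate times coupling partner, so on dividing by the substrate charge, that charge cancels, and the share lost per hour at the start follows the partner's concentration, equal in both flasks.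

If exchange keeps the two hands equal, the logarithm of the partner's remaining share over the substrates' remaining share grows by g times (one minus r) times the time, where r is substrates charged over partner charged. The last oak reading, with r at 1.60, gave 0.0632 h⁻¹. This g is the pool rate: the share of the remaining substrates that reacts per hour with the partner at its full charge.

In the flask r is 0.800, so over 20 h that ratio reaches 1.29, and solving for the share reacted gave me 59.0%. This number rests on my assumption that exchange keeps the two hands equal.

The forecast differed: y 45%, excess 93%, exchange hardly takes part, on the ground “so I guess exchange is slow”.

The flask gave y 59.2%, excess 92.9%, and exchange that keeps pace, 95% of the way.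

    coupling partner + left-handed substrate → left-handed product (k = 2.60 L mol⁻¹ h⁻¹)
    coupling partner + right-handed substrate → right-handed product (k = 0.0911 L mol⁻¹ h⁻¹)
    left-handed substrate + racemization catalyst ⇌ right-handed substrate + racemization catalyst, rate k3*[racemization catalyst]*[left-handed substrate] forward; the back reaction follows from the equilibrium constant (k = 1390 L mol⁻¹ h⁻¹)
    coupling partner + precatalyst → racemization catalyst + spent reagent (k = 13.2 L mol⁻¹ h⁻¹)
    racemization catalyst + added ligand ⇌ idle complex (K = 160 L mol⁻¹, k = 26.3 L mol⁻¹ h⁻¹)

My 59.0%, reckoned from the last oak reading with its scatter, stood 0.26 points from the flask's y. In the neighbouring flask, charged with 0.12 M of coupling partner, I scaled the pool rate with that charge to 0.152 h⁻¹, and r became 0.333. The ratio then reached 7.56, which gave 90.8%. That neighbouring flask gave y 90.5%, with right-handed product at 3.48%.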